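**Remark on the chemistry (assumption):** the all-E isomer drawn, (3R,3'R,6'R)-7,8-didehydro-β,ε-carotene-3,3'-diol (monadoxanthin), is the target. Compounds 3, 12, 17, 20 and 24 are taken as catalogue materials (all are industrial terpenoid building blocks). Carotenoid numbering (C1–C15, C1'–C15') is used throughout.

**Plan**
1. Cuts: C11=C12 and C11'=C12' (two Wittig bonds) split the chain into an ε-end C15 phosphonium salt, the C10 trienedial and a 7,8-didehydro β-end C15 phosphonium salt. C7'=C8' (Julia–Kocienski) and C6–C7 (Sonogashira) detach the rings, and the ε-ring is cut across C4'–C5' and C1'–C6'.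
2. Enabling feature: ring atoms C1'(Me2)–C2'–C3'(O)–C4' are the skeleton of mesityl oxide, and C5'(CH3)/C6'(H, side chain) are the central and α-carbons of an allenoate. The C3' oxygen is 1,4 to C6' and C1' is a tertiary, cation-stabilising terminus, so a catalysed [4+2] of the cross-conjugated silyl dienol ether with ethyl buta-2,3-dienoate closes the ε-ring in one operation. The exocyclic methylene left by the allene is then moved into the ring as C4'=C5'.
3. Forward order: ε-ring (steps 1–3), then C7'=C8', then the C11' phosphonium salt. β-ring enol triflate, then C6–C7, the C11 salt and C11=C12 with the dialdehyde. The halves meet at C11'=C12', followed by desilylation.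
4. Stereochemistry: C6' from the catalyst-controlled cycloaddition; C3' from substrate-controlled hydride delivery anti to the axial C1' methyl; C3 from (4R,6R)-actinol. Alkene geometry comes from E-configured building blocks (12, 20, 24) and E-selective Julia–Kocienski and Wittig steps.

Key step: step 2

**Route**

Step 1
Reactants: 1 mesityl oxide
Product: 2 tert-butyldimethyl[(4-methylpenta-1,3-dien-2-yl)oxy]silane
Conditions: LiN(iPr)2, THF, −78 °C; then tBuMe2SiCl, DMPU, −78 °C → rt
Reagents that add atoms: tert-butyldimethylsilyl chloride CC(C)(C)[Si](C)(C)Cl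
Why: Kinetic deprotonation of the enone at the methyl ketone side gives the cross-conjugated lithium dienolate, which is O-silylated to the 2-siloxydiene (kinetic silyl enol ether formation).

Step 2
Reactants: 2 tert-butyldimethyl[(4-methylpenta-1,3-dien-2-yl)oxy]silane; 3 ethyl buta-2,3-dienoate
Product: 4 ethyl (1S)-4-[(tert-butyldimethylsilyl)oxy]-2,2-dimethyl-6-methylidenecyclohex-3-ene-1-carboxylate
Conditions: B-(o-tolyl)oxazaborolidine from α,α-diphenylprolinol, protonated with HNTf2 (20 mol%; catalyst enantiomer chosen for the (1S)-ester), CH2Cl2, −78 → −20 °C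
Reagents that add atoms: none
Why: Proposed new method: the chiral boron cation binds the ester carbonyl of 3, the unhindered C4' terminus of the siloxydiene attacks the central allene carbon (future C5') and the ester-bearing carbon (C6') then bonds to C1', either in one strongly asynchronous transition state or through a silyloxyallyl cation/boron enolate pair that the two C1' methyl groups stabilise, which is why the Z-methyl that retards ordinary Diels–Alder reactions of 4-methylpenta-1,3-dienes should be tolerated. The closest known reaction types are the oxazaborolidinium-catalysed Diels–Alder reaction of 2-siloxybutadienes with acrylate esters and the Lewis-acid-promoted [4+2] addition of dienes to the conjugated bond of allenoates. The ε-ring closes as a suprafacial [4π+2π] cycloaddition, in the stepwise limit by 6-endo-trig collapse of the enolate carbon C6' onto the cationic terminus C1'. C6', the only new stereocentre, is set by the catalyst: the diene must add to the Re face of the allenoate α-carbon, which the suitably configured catalyst is expected to expose when the ester is held by the B–O=C and α-C–H···O contacts (both enantiomers are equally accessible, and the one to be taken is fixed by a first correlation). Regiochemistry (C4' to the β-carbon, silyloxy 1,4 to the ester) follows from the polarity of both partners, site selectivity from activation of the conjugated allene bond only, and six- over four-membered ring formation from the tertiary allyl-cation character of C1', to which a kinetically formed cyclobutane can re-ionise.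

Step 3
Reactants: 4 ethyl (1S)-4-[(tert-butyldimethylsilyl)oxy]-2,2-dimethyl-6-methylidenecyclohex-3-ene-1-carboxylate
Product: 7 (4R)-4-(hydroxymethyl)-3,5,5-trimethylcyclohex-2-en-1-one, via silyl enol ether alcohol 5 (not isolated), via deconjugated ketone 6 (not isolated)
Conditions: LiAlH4, Et2O, 0 °C; then 2 M HCl, THF, rt
Reagents that add atoms: none
Why: Hydride reduction of the hindered ester removes the group that would acidify C6'–H, then aqueous acid hydrolyses the silyl enol ether and moves the exocyclic C5'=CH2 bond into conjugation through the C3'–C4' enol (deconjugated-to-conjugated enone isomerisation), leaving the C6' stereocentre untouched.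

Step 4
Reactants: 7 (4R)-4-(hydroxymethyl)-3,5,5-trimethylcyclohex-2-en-1-one
Product: 8 (4R)-3,5,5-trimethyl-4-{[(1-phenyl-1H-tetrazol-5-yl)sulfanyl]methyl}cyclohex-2-en-1-one
Conditions: 1-phenyl-1H-tetrazole-5-thiol, PPh3, DIAD, THF, 0 °C → rt
Reagents that add atoms: 1-phenyl-1H-tetrazole-5-thiol SC1=NN=NN1c1ccccc1
Why: Mitsunobu thioetherification of the primary alcohol with the acidic tetrazole thiol, the β,β-disubstituted enone being too hindered for thia-Michael addition.

Step 5
Reactants: 8 (4R)-3,5,5-trimethyl-4-{[(1-phenyl-1H-tetrazol-5-yl)sulfanyl]methyl}cyclohex-2-en-1-one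
Product: 9 (1R,4R)-3,5,5-trimethyl-4-{[(1-phenyl-1H-tetrazol-5-yl)sulfanyl]methyl}cyclohex-2-en-1-ol
Conditions: LiBH(sBu)3, THF, −78 °C; aq NH4Cl
Reagents that add atoms: none
Why: 1,2-Reduction of the β-substituted enone with a bulky trialkylborohydride under steric approach control: the axial C1' methyl shields the carbonyl face it shares, so hydride should enter from the face of the pseudoaxial C6' side arm and place the new C3' hydroxyl trans to it (3'R).

Step 6
Reactants: 9 (1R,4R)-3,5,5-trimethyl-4-{[(1-phenyl-1H-tetrazol-5-yl)sulfanyl]methyl}cyclohex-2-en-1-ol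
Product: 10 5-({[(1R,4R)-4-[(tert-butyldimethylsilyl)oxy]-2,6,6-trimethylcyclohex-2-en-1-yl]methyl}sulfanyl)-1-phenyl-1H-tetrazole
Conditions: tBuMe2SiCl, imidazole, DMF, rt
Reagents that add atoms: tert-butyldimethylsilyl chloride CC(C)(C)[Si](C)(C)Cl
Why: Silyl ether protection of the secondary allylic alcohol so that C3'–O survives the later base, hydride and bromination steps.

Step 7
Reactants: 10 5-({[(1R,4R)-4-[(tert-butyldimethylsilyl)oxy]-2,6,6-trimethylcyclohex-2-en-1-yl]methyl}sulfanyl)-1-phenyl-1H-tetrazole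
Product: 11 5-({[(1R,4R)-4-[(tert-butyldimethylsilyl)oxy]-2,6,6-trimethylcyclohex-2-en-1-yl]methyl}sulfonyl)-1-phenyl-1H-tetrazole
Conditions: (NH4)6Mo7O24·4H2O (10 mol%), 30% H2O2, EtOH, 0 °C → rt
Reagents that add atoms: hydrogen peroxide OO
Why: Molybdate-catalysed peroxide oxidation of the sulfide to the sulfone, chemoselective over the trisubstituted alkene and the silyl ether.

Step 8
Reactants: 11 5-({[(1R,4R)-4-[(tert-butyldimethylsilyl)oxy]-2,6,6-trimethylcyclohex-2-en-1-yl]methyl}sulfonyl)-1-phenyl-1H-tetrazole; 12 ethyl (2E)-3-methyl-4-oxobut-2-enoate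
Product: 13 ethyl (2E,4E)-5-[(1R,4R)-4-[(tert-butyldimethylsilyl)oxy]-2,6,6-trimethylcyclohex-2-en-1-yl]-3-methylpenta-2,4-dienoate
Conditions: KN(SiMe3)2, DME, −60 °C; then 12, −60 °C → rt
Reagents that add atoms: none
Why: Julia–Kocienski olefination: the metalated tetrazolyl sulfone adds to the aldehyde, and Smiles rearrangement with loss of SO2 and tetrazololate should give the E C7'=C8' alkene, while C9'=C10' geometry comes from 12 and C6' is not acidified by the β-sulfonyl group.

Step 9
Reactants: 13 ethyl (2E,4E)-5-[(1R,4R)-4-[(tert-butyldimethylsilyl)oxy]-2,6,6-trimethylcyclohex-2-en-1-yl]-3-methylpenta-2,4-dienoate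
Product: 14 (2E,4E)-5-[(1R,4R)-4-[(tert-butyldimethylsilyl)oxy]-2,6,6-trimethylcyclohex-2-en-1-yl]-3-methylpenta-2,4-dien-1-ol
Conditions: iBu2AlH, CH2Cl2, −78 °C; aq KNaC4H4O6 work-up
Reagents that add atoms: none
Why: 1,2-Reduction of the dienoate to the allylic alcohol with the aluminium hydride, which leaves the silyl ether and the diene untouched.

Step 10
Reactants: 14 (2E,4E)-5-[(1R,4R)-4-[(tert-butyldimethylsilyl)oxy]-2,6,6-trimethylcyclohex-2-en-1-yl]-3-methylpenta-2,4-dien-1-ol
Product: 16 [(2E,4E)-5-[(1R,4R)-4-[(tert-butyldimethylsilyl)oxy]-2,6,6-trimethylcyclohex-2-en-1-yl]-3-methylpenta-2,4-dien-1-yl]triphenylphosphonium bromide, via allylic bromide 15 (not isolated)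
Conditions: CBr4, PPh3, CH2Cl2, 0 °C; then second portion of PPh3, rt
Reagents that add atoms: carbon tetrabromide BrC(Br)(Br)Br; triphenylphosphine c1ccc(cc1)P(c1ccccc1)c1ccccc1
Why: Appel bromination (SN2, no allyl cation, so the C9'=C10' geometry and the acid-sensitive allylic C3'–O bond are kept) followed by quaternisation of PPh3 by the allylic bromide.

Step 11
Reactants: 17 (4R,6R)-4-hydroxy-2,2,6-trimethylcyclohexan-1-one
Product: 18 (4R,6R)-4-[(tert-butyldimethylsilyl)oxy]-2,2,6-trimethylcyclohexan-1-one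
Conditions: tBuMe2SiCl, imidazole, DMF, rt
Reagents that add atoms: tert-butyldimethylsilyl chloride CC(C)(C)[Si](C)(C)Cl
Why: Silyl ether protection of the chiral-pool alcohol (future C3) before enolisation.

Step 12
Reactants: 18 (4R,6R)-4-[(tert-butyldimethylsilyl)oxy]-2,2,6-trimethylcyclohexan-1-one
Product: 19 (4R)-4-[(tert-butyldimethylsilyl)oxy]-2,6,6-trimethylcyclohex-1-en-1-yl trifluoromethanesulfonate
Conditions: LiN(iPr)2, THF, −78 → 0 °C; then PhNTf2, −78 °C → rt
Reagents that add atoms: N-phenylbis(trifluoromethanesulfonimide) FC(F)(F)S(=O)(=O)N(c1ccccc1)S(=O)(=O)C(F)(F)F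
Why: The ketone has a single α-hydrogen (the other α-carbon is quaternary), so enolate O-triflation can only give the tetrasubstituted C5=C6 enol triflate, with the C3 stereocentre remote and untouched.

Step 13
Reactants: 19 (4R)-4-[(tert-butyldimethylsilyl)oxy]-2,6,6-trimethylcyclohex-1-en-1-yl trifluoromethanesulfonate; 20 (2E)-3-methylpent-2-en-4-yn-1-ol
Product: 21 (2E)-5-[(4R)-4-[(tert-butyldimethylsilyl)oxy]-2,6,6-trimethylcyclohex-1-en-1-yl]-3-methylpent-2-en-4-yn-1-ol
Conditions: Pd(PPh3)4 (5 mol%), CuI (10 mol%), Et3N, DMF, rt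
Reagents that add atoms: none
Why: Sonogashira coupling of the vinyl triflate with the terminal alkyne forms C6–C7 and carries the E C9=C10 bond of 20 unchanged.

Step 14
Reactants: 21 (2E)-5-[(4R)-4-[(tert-butyldimethylsilyl)oxy]-2,6,6-trimethylcyclohex-1-en-1-yl]-3-methylpent-2-en-4-yn-1-ol
Product: 23 [(2E)-5-[(4R)-4-[(tert-butyldimethylsilyl)oxy]-2,6,6-trimethylcyclohex-1-en-1-yl]-3-methylpent-2-en-4-yn-1-yl]triphenylphosphonium bromide, via enynyl bromide 22 (not isolated)
Conditions: CBr4, PPh3, CH2Cl2, 0 °C; then second portion of PPh3, rt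
Reagents that add atoms: carbon tetrabromide BrC(Br)(Br)Br; triphenylphosphine c1ccc(cc1)P(c1ccccc1)c1ccccc1
Why: Appel bromination and phosphine quaternisation under neutral conditions, which avoid the allyl cation that would scramble the 9E geometry.

Step 15
Reactants: 23 [(2E)-5-[(4R)-4-[(tert-butyldimethylsilyl)oxy]-2,6,6-trimethylcyclohex-1-en-1-yl]-3-methylpent-2-en-4-yn-1-yl]triphenylphosphonium bromide; 24 (2E,4E,6E)-2,7-dimethylocta-2,4,6-trienedial (3 equiv)
Product: 25 (2E,4E,6E,8E,10E)-13-[(4R)-4-[(tert-butyldimethylsilyl)oxy]-2,6,6-trimethylcyclohex-1-en-1-yl]-2,7,11-trimethyltrideca-2,4,6,8,10-pentaen-12-ynal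
Conditions: NaOMe, CH2Cl2/MeOH, 0 °C → rt; then heptane, 70 °C, dark
Reagents that add atoms: none
Why: Wittig olefination of one aldehyde group of the symmetrical dialdehyde (used in excess to suppress double condensation) by the semi-stabilised allylic ylide forms C11=C12, and any hindered 11Z isomer should revert to E on gentle heating without iodine, which would endanger 9E.

Step 16
Reactants: 16 [(2E,4E)-5-[(1R,4R)-4-[(tert-butyldimethylsilyl)oxy]-2,6,6-trimethylcyclohex-2-en-1-yl]-3-methylpenta-2,4-dien-1-yl]triphenylphosphonium bromide; 25 (2E,4E,6E,8E,10E)-13-[(4R)-4-[(tert-butyldimethylsilyl)oxy]-2,6,6-trimethylcyclohex-1-en-1-yl]-2,7,11-trimethyltrideca-2,4,6,8,10-pentaen-12-ynal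
Product: 26 (3R,3'R,6'R)-3,3'-bis[(tert-butyldimethylsilyl)oxy]-7,8-didehydro-β,ε-carotene (all-E)
Conditions: NaOMe, CH2Cl2/MeOH, 0 °C → rt; then heptane, 70 °C, dark
Reagents that add atoms: none
Why: The second Wittig olefination joins the two halves at C11'=C12' under mild alkoxide conditions that touch neither silyl ether nor the C6' stereocentre, with thermal Z-to-E equilibration of the new disubstituted bond.

Step 17
Reactants: 26 (3R,3'R,6'R)-3,3'-bis[(tert-butyldimethylsilyl)oxy]-7,8-didehydro-β,ε-carotene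
Product: 27 (3R,3'R,6'R)-7,8-didehydro-β,ε-carotene-3,3'-diol (all-E; monadoxanthin)
Conditions: Bu4NF, THF, 0 °C → rt, dark, under argon
Reagents that add atoms: none
Why: Fluoride desilylation frees both hydroxyl groups without acid, to which the allylic C3' alcohol of the ε-ring is sensitive.

**Compound list**
1 | mesityl oxide (4-methylpent-3-en-2-one) | CC(=O)C=C(C)C | starting material
2 | tert-butyldimethyl[(4-methylpenta-1,3-dien-2-yl)oxy]silane | C=C(O[Si](C)(C)C(C)(C)C)C=C(C)C | intermediate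
3 | ethyl buta-2,3-dienoate | C=C=CC(=O)OCC | starting material
4 | ethyl (1S)-4-[(tert-butyldimethylsilyl)oxy]-2,2-dimethyl-6-methylidenecyclohex-3-ene-1-carboxylate | C=C1CC(O[Si](C)(C)C(C)(C)C)=CC(C)(C)[C@H]1C(=O)OCC | intermediate
5 | [(1S)-4-[(tert-butyldimethylsilyl)oxy]-2,2-dimethyl-6-methylidenecyclohex-3-en-1-yl]methanol | C=C1CC(O[Si](C)(C)C(C)(C)C)=CC(C)(C)[C@H]1CO | intermediate
6 | (4R)-4-(hydroxymethyl)-3,3-dimethyl-5-methylidenecyclohexan-1-one | C=C1CC(=O)CC(C)(C)[C@H]1CO | intermediate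
7 | (4R)-4-(hydroxymethyl)-3,5,5-trimethylcyclohex-2-en-1-one | CC1=CC(=O)CC(C)(C)[C@H]1CO | intermediate
8 | (4R)-3,5,5-trimethyl-4-{[(1-phenyl-1H-tetrazol-5-yl)sulfanyl]methyl}cyclohex-2-en-1-one | CC1=CC(=O)CC(C)(C)[C@H]1CSC2=NN=NN2c3ccccc3 | intermediate
9 | (1R,4R)-3,5,5-trimethyl-4-{[(1-phenyl-1H-tetrazol-5-yl)sulfanyl]methyl}cyclohex-2-en-1-ol | CC1=C[C@H](O)CC(C)(C)[C@H]1CSC2=NN=NN2c3ccccc3 | intermediate
10 | 5-({[(1R,4R)-4-[(tert-butyldimethylsilyl)oxy]-2,6,6-trimethylcyclohex-2-en-1-yl]methyl}sulfanyl)-1-phenyl-1H-tetrazole | CC1=C[C@H](O[Si](C)(C)C(C)(C)C)CC(C)(C)[C@H]1CSC2=NN=NN2c3ccccc3 | intermediate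
11 | 5-({[(1R,4R)-4-[(tert-butyldimethylsilyl)oxy]-2,6,6-trimethylcyclohex-2-en-1-yl]methyl}sulfonyl)-1-phenyl-1H-tetrazole | CC1=C[C@H](O[Si](C)(C)C(C)(C)C)CC(C)(C)[C@H]1CS(=O)(=O)C2=NN=NN2c3ccccc3 | intermediate
12 | ethyl (2E)-3-methyl-4-oxobut-2-enoate | CCOC(=O)/C=C(\C)C=O | starting material
13 | ethyl (2E,4E)-5-[(1R,4R)-4-[(tert-butyldimethylsilyl)oxy]-2,6,6-trimethylcyclohex-2-en-1-yl]-3-methylpenta-2,4-dienoate | CC1=C[C@H](O[Si](C)(C)C(C)(C)C)CC(C)(C)[C@H]1/C=C/C(C)=C/C(=O)OCC | intermediate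
14 | (2E,4E)-5-[(1R,4R)-4-[(tert-butyldimethylsilyl)oxy]-2,6,6-trimethylcyclohex-2-en-1-yl]-3-methylpenta-2,4-dien-1-ol | CC1=C[C@H](O[Si](C)(C)C(C)(C)C)CC(C)(C)[C@H]1/C=C/C(C)=C/CO | intermediate
15 | tert-butyl{[(1R,4R)-4-[(1E,3E)-5-bromo-3-methylpenta-1,3-dien-1-yl]-3,5,5-trimethylcyclohex-2-en-1-yl]oxy}dimethylsilane | CC1=C[C@H](O[Si](C)(C)C(C)(C)C)CC(C)(C)[C@H]1/C=C/C(C)=C/CBr | intermediate
16 | [(2E,4E)-5-[(1R,4R)-4-[(tert-butyldimethylsilyl)oxy]-2,6,6-trimethylcyclohex-2-en-1-yl]-3-methylpenta-2,4-dien-1-yl]triphenylphosphonium bromide | CC1=C[C@H](O[Si](C)(C)C(C)(C)C)CC(C)(C)[C@H]1/C=C/C(C)=C/C[P+](c2ccccc2)(c2ccccc2)c2ccccc2.[Br-] | intermediate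
17 | (4R,6R)-4-hydroxy-2,2,6-trimethylcyclohexan-1-one (actinol) | C[C@@H]1C[C@@H](O)CC(C)(C)C1=O | starting material
18 | (4R,6R)-4-[(tert-butyldimethylsilyl)oxy]-2,2,6-trimethylcyclohexan-1-one | C[C@@H]1C[C@@H](O[Si](C)(C)C(C)(C)C)CC(C)(C)C1=O | intermediate
19 | (4R)-4-[(tert-butyldimethylsilyl)oxy]-2,6,6-trimethylcyclohex-1-en-1-yl trifluoromethanesulfonate | FC(F)(F)S(=O)(=O)OC1=C(C)C[C@@H](O[Si](C)(C)C(C)(C)C)CC1(C)C | intermediate
20 | (2E)-3-methylpent-2-en-4-yn-1-ol | C#C/C(C)=C/CO | starting material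
21 | (2E)-5-[(4R)-4-[(tert-butyldimethylsilyl)oxy]-2,6,6-trimethylcyclohex-1-en-1-yl]-3-methylpent-2-en-4-yn-1-ol | OC/C=C(\C)C#CC1=C(C)C[C@@H](O[Si](C)(C)C(C)(C)C)CC1(C)C | intermediate
22 | {[(1R)-4-[(3E)-5-bromo-3-methylpent-3-en-1-yn-1-yl]-3,5,5-trimethylcyclohex-3-en-1-yl]oxy}(tert-butyl)dimethylsilane | BrC/C=C(\C)C#CC1=C(C)C[C@@H](O[Si](C)(C)C(C)(C)C)CC1(C)C | intermediate
23 | [(2E)-5-[(4R)-4-[(tert-butyldimethylsilyl)oxy]-2,6,6-trimethylcyclohex-1-en-1-yl]-3-methylpent-2-en-4-yn-1-yl]triphenylphosphonium bromide | [Br-].c1ccccc1[P+](c1ccccc1)(c1ccccc1)C/C=C(\C)C#CC1=C(C)C[C@@H](O[Si](C)(C)C(C)(C)C)CC1(C)C | intermediate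
24 | (2E,4E,6E)-2,7-dimethylocta-2,4,6-trienedial | O=C/C(C)=C/C=C/C=C(\C)C=O | starting material
25 | (2E,4E,6E,8E,10E)-13-[(4R)-4-[(tert-butyldimethylsilyl)oxy]-2,6,6-trimethylcyclohex-1-en-1-yl]-2,7,11-trimethyltrideca-2,4,6,8,10-pentaen-12-ynal | O=C/C(C)=C/C=C/C=C(C)/C=C/C=C(\C)C#CC1=C(C)C[C@@H](O[Si](C)(C)C(C)(C)C)CC1(C)C | intermediate
26 | (3R,3'R,6'R)-3,3'-bis[(tert-butyldimethylsilyl)oxy]-7,8-didehydro-β,ε-carotene | CC1=C[C@H](O[Si](C)(C)C(C)(C)C)CC(C)(C)[C@H]1/C=C/C(C)=C/C=C/C(C)=C/C=C/C=C(C)/C=C/C=C(\C)C#CC1=C(C)C[C@@H](O[Si](C)(C)C(C)(C)C)CC1(C)C | intermediate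
27 | (3R,3'R,6'R)-7,8-didehydro-β,ε-carotene-3,3'-diol (monadoxanthin) | CC1=C[C@H](O)CC(C)(C)[C@H]1/C=C/C(C)=C/C=C/C(C)=C/C=C/C=C(C)/C=C/C=C(\C)C#CC1=C(C)C[C@@H](O)CC1(C)C | target

**Totals**
Total step count: 17. Longest linear sequence: 12 (steps 1–10, 16, 17).

**Steps most likely to fail**

1. Step 2 (the labelled step). The cycloaddition may stop at the open-chain Mukaiyama–Michael stage, divert into four-membered ring formation, lose the silyl group from the diene under the acidic catalyst, or proceed with poor facial selectivity at C6'. The fallback uses known chemistry, sets out from 1 and returns at 7. BF3·OEt2-mediated Michael addition/aldol condensation of 1 with ethyl acetoacetate forms the same two ring bonds without stereocontrol and gives racemic ethyl 2,6,6-trimethyl-4-oxocyclohex-2-ene-1-carboxylate F1. Saponification (NaOH, aq EtOH) gives racemic 2,6,6-trimethyl-4-oxocyclohex-2-ene-1-carboxylic acid F2. Classical resolution by crystallisation gives the 1-phenylethylammonium (1R)-2,6,6-trimethyl-4-oxocyclohex-2-ene-1-carboxylate F3 (amine antipode fixed by trial), and dilute HCl releases (1R)-2,6,6-trimethyl-4-oxocyclohex-2-ene-1-carboxylic acid F4. Chemoselective reduction of the carboxyl group (BH3·SMe2, THF, 0 °C) then leads to 7.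

2. Step 5. Hydride may enter from the face of the axial C1' methyl (loss of facial selectivity, giving the 3'-epimer), or conjugate reduction may compete. The fallback sets out from 8 and returns at 9. Luche reduction (NaBH4, CeCl3·7H2O, MeOH, −40 °C) gives clean 1,2-reduction; any trans alcohol is used directly, and the cis alcohol (1S,4R)-3,5,5-trimethyl-4-{[(1-phenyl-1H-tetrazol-5-yl)sulfanyl]methyl}cyclohex-2-en-1-ol F5 is separated. Mitsunobu esterification with 4-nitrobenzoic acid (PPh3, DIAD, THF) inverts C3' to (1R,4R)-3,5,5-trimethyl-4-{[(1-phenyl-1H-tetrazol-5-yl)sulfanyl]methyl}cyclohex-2-en-1-yl 4-nitrobenzoate F6, and methanolysis (K2CO3, MeOH) gives 9.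

3. Step 8. E selectivity at C7'=C8' may erode with the conjugated aldehyde, or the metalated tetrazolyl sulfone may self-condense before it meets the aldehyde. The fallback sets out from 11 and returns at 13. The sulfone anion (KN(SiMe3)2, THF, −78 °C) is alkylated with ethyl (2E)-4-bromo-3-methylbut-2-enoate to ethyl (2E)-5-[(1R,4R)-4-[(tert-butyldimethylsilyl)oxy]-2,6,6-trimethylcyclohex-2-en-1-yl]-3-methyl-5-[(1-phenyl-1H-tetrazol-5-yl)sulfonyl]pent-2-enoate F7 (epimers at the sulfonyl carbon). Base-induced 1,2-elimination of the sulfinate (DBU, toluene, 60 °C) then forms the conjugated E C7'=C8' bond of 13.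

**Further compounds**
F1 | step 2 | ethyl 2,6,6-trimethyl-4-oxocyclohex-2-ene-1-carboxylate (racemic) | CCOC(=O)C1C(C)=CC(=O)CC1(C)C
F2 | step 2 | 2,6,6-trimethyl-4-oxocyclohex-2-ene-1-carboxylic acid (racemic) | OC(=O)C1C(C)=CC(=O)CC1(C)C
F3 | step 2 | 1-phenylethylammonium (1R)-2,6,6-trimethyl-4-oxocyclohex-2-ene-1-carboxylate | CC1=CC(=O)CC(C)(C)[C@H]1C(=O)[O-].CC([NH3+])c1ccccc1
F4 | step 2 | (1R)-2,6,6-trimethyl-4-oxocyclohex-2-ene-1-carboxylic acid | CC1=CC(=O)CC(C)(C)[C@H]1C(=O)O
F5 | step 5 | (1S,4R)-3,5,5-trimethyl-4-{[(1-phenyl-1H-tetrazol-5-yl)sulfanyl]methyl}cyclohex-2-en-1-ol | CC1=C[C@@H](O)CC(C)(C)[C@H]1CSC2=NN=NN2c3ccccc3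
F6 | step 5 | (1R,4R)-3,5,5-trimethyl-4-{[(1-phenyl-1H-tetrazol-5-yl)sulfanyl]methyl}cyclohex-2-en-1-yl 4-nitrobenzoate | CC1=C[C@H](OC(=O)c2ccc(cc2)[N+](=O)[O-])CC(C)(C)[C@H]1CSC3=NN=NN3c4ccccc4
F7 | step 8 | ethyl (2E)-5-[(1R,4R)-4-[(tert-butyldimethylsilyl)oxy]-2,6,6-trimethylcyclohex-2-en-1-yl]-3-methyl-5-[(1-phenyl-1H-tetrazol-5-yl)sulfonyl]pent-2-enoate | CC1=C[C@H](O[Si](C)(C)C(C)(C)C)CC(C)(C)[C@H]1C(C/C(C)=C/C(=O)OCC)S(=O)(=O)C2=NN=NN2c3ccccc3
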